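A small charge of free catalyst has to serve the whole starting material, so it must go round 6.67 times, and counting those laps is the reckoning.

starting material 0.20 M; partner 1.00 M; scavenger 0.160 M; free catalyst 30 mM; time 40 h

- part of the starting material that has reacted at 40 h
- share of the unused partner that is free and not bound as idle adduct, at 40 h

    starting material + catalyst intermediate C → catalyst intermediate D (k1 = 0.0697 L mol⁻¹ min⁻¹)
    catalyst intermediate B ⇌ catalyst intermediate C (K2 = 24, k2 = 0.0324 min⁻¹)
    catalyst intermediate A ⇌ released group + catalyst intermediate B (K3 = 0.39 M, k3 = 1.70 min⁻¹)
    catalyst intermediate D → free catalyst + product (k4 = 0.0377 min⁻¹)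
    scavenger + released group → scavenged by-product (k5 = 2.14 L mol⁻¹ min⁻¹)
    partner + free catalyst → catalyst intermediate A (k6 = 0.0267 L mol⁻¹ min⁻¹)
    partner + released group ⇌ idle adduct, settled at all times (K7 = 0.38 L mol⁻¹)

Define the fixed lap as the time one catalyst spends per turnover on everything except waiting for starting material, the sum of the reciprocal forward rates with partner held at its charge: 95.4 min.

Now take two extremes. If c(starting material) never thinned, each lap would cost 2.79 h, and the laps would end after 18.6 h. If the fixed lap cost nothing, the catalyst would sit wholly as catalyst intermediate C, the decay would be pseudo-first-order, and 99.3% would react. You must pay both bills, so the real flask lies under that ceiling. The fixed laps take 10.6 h, about a quarter of the time, and the remaining 29.4 h of waiting gives me 97.5%.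

For the partner, released group cannot exceed the charges of starting material and catalyst together, less the 0.160 M the scavenger can take. That puts the free share at 97.4% or above.

The forecast says 96.7% and 98.1%, with “the late rate limited by its reaction with intermediate C”. The simulation gives 96.5% and 98.2%, so my conversion stands 1.00 percentage point higher.

Scavenger fell from 67.1% at 4.00 h to 0.634% at 20.0 h while released group went from 7.01 × 10⁻⁴ M to 0.00914 M; by 40.0 h scavenger stood at 0%, with released group at 0.0479 M beside 0.0139 M of idle adduct. Catalyst intermediate C was the resting state: at 20.0 h, the wait for starting material against the fixed lap puts 73.9% of the catalyst there, and the flask held 68.8%.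

In the neighbour flask with 0.018 M of free catalyst, 11.1 laps cost 17.7 h, which gives 81.4%. The computed answer for that flask is 82.2%.

Its constants stand for no real mixture.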